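(The data come from a simulation for substances that don't exist; noise was put on by code.)

Whatever the flask does, the charge stays on the books: starting material, target and anything the analysis does not show add up to the charge at every hour. So the thing to follow is the share of reacted material that is still target.

all flasks: starting material 35 mM

| flask | reagent | second substrate | third substrate | remark | time |
|---|---|---|---|---|---|
| north-east | 0.17 equiv | 1 equiv | 0.20 equiv | run made earlier |  |
| south | 13 equiv | 1 equiv | 0.20 equiv | run made earlier |  |
| gamma | 0.120 equiv | 1.00 equiv | 0.200 equiv |  | 20 h |
| epsilon | 0.400 equiv | 1.00 equiv | 0.200 equiv |  | 20 h |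
| theta | 1.20 equiv | 1.00 equiv | 0.200 equiv |  | 20 h |
| alpha | 4.00 equiv | 1.00 equiv | 0.200 equiv |  | 20 h |
| zeta | 10.0 equiv | 1.00 equiv | 0.200 equiv |  | 20 h |

- north-east (time / h: target / %, starting material / %): 1.00: 1.1, 98.3; 1.50: 1.2, 98.5; 2.50: 1.9, 97.6; 4.00: 2.9, 96.7; 6.00: 2.4, 95.8; 10.0: 2.4, 95.4; 15.0: 2.8, 95.4
- south (time / h: target / %, starting material / %): 0.833: 47.6, 49.3; 2.00: 70.0, 19.9; 4.00: 71.1, 4.9; 6.00: 62.2, 1.5; 8.00: 54.0, 0.4; 12.0: 42.9, 0; 15.0: 37.4, 0.2

(each reading ± 0.3 percentage points)

- the analysis behind the earlier runs scatters by 0.3 percentage points, standard deviation
- "hardly changes" means that all values lie within two and a half points (for a concentration: within two and a half percent of the largest)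

- amount of target at the end, in percent of the starting material charged for gamma, epsilon, theta, alpha, zeta, in this order
- how that number moves from the first to the last of them (rises all the way / falls, then rises / rises, then falls / falls all the way / hardly changes)

In the south run starting material reads 0.4% at 8.00 h, yet target goes on falling, from 54.0% to 37.4% at 15.0 h. The fall slows, as a fraction of the charge per hour, from 0.0278 /h to 0.0183 /h. The own reckoning here reads this as target relaxing towards a level above zero. Setting the slope proportional to the height above that level gives two readings:

relaxation rate = 0.113 /h

floor = 24.0%

This floor is the share of reacted material that stays target once the relaxation is over. Younger material stands higher: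

share = floor + (whole − floor) × exp(−rate × age)

At low loading conversion is taken as proportional to reagent, scaled from the north-east stop, so gamma reaches 3.25%. Two ways then give its target. The last north-east share, 60.9%, gives 1.98%. The south rule, with target made near 4.00 h and so aged 16.0 h, gives a share of 36.4% and 1.18%.

They part, so the rule is held against the north-east run itself. It predicts 2.87% at 10.0 h and 2.11% at 15.0 h, where the readings are 2.4% and 2.8%. The misses lie on opposite sides, and the means are 2.49% and 2.60%. The first way leans on one high reading of a small number, with a scatter of 0.3 percentage points, so the rule is kept.

At high loading the south run's pseudo-first-order loss of starting material, 0.807 /h at 13 equiv, scaled to each charge, sets a mean time of formation. Conversion is taken as complete there. The row then reads: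

gamma 1.18%, epsilon 3.94%, theta 11.8%

alpha 36.4%, zeta 33.4%

Zeta stands lower than alpha, its target being older, so the row rises and then falls.

The forecast differs in size, with 1.9%, 9.5%, 34%, 71% and 45% (rises, then falls), reasoning that the “target is then over-reacted about 0.12 times as fast”.

The flasks give 1.26%, 4.44%, 15.4%, 36.3% and 33.4%: rises, then falls.

    starting material + reagent → target (k = 1.98 /M/h)
    second substrate + reagent → second product (k = 4.92 /M/h)
    third substrate + reagent → third product (k = 0.293 /M/h)
    target ⇌ isomer of the product (K = 2.40, k = 0.112 /h)

The unseen part is chiefly the isomer of the product, 66.6% in zeta at 20.0 h beside 33.4% target. The turning of target into that isomer, both ways, is the main reason zeta holds 33.4% target, for without this step it ends at >99.9%. The floor of 24.0%, read off the south run's slopes, lies below the level target reaches: after 200 h zeta stands at 29.4%, and alpha, with starting material at 0%, also stands at 29.4% target.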